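A direct plan would tribrominate guaiacol A1 to 2,3,4-tribromo-6-methoxyphenol A2 and O-methylate it to 1,2,3-tribromo-4,5-dimethoxybenzene A3. It would then join A3 to 2,4,6-trimethoxybenzaldehyde A4 by a nickel-catalysed coupling in which hydrazine turns the aldehyde carbon into a benzyl nucleophile, monobrominate ring B of the pentamethyl ether A5 to A6, and cleave all five ethers with BBr3.
Weakest steps:
- The aryl–CH2 coupling: zerovalent nickel would have to pick one outer C–Br bond out of three in A3 and accept a di-ortho-substituted, electron-rich hydrazone under strongly basic, reducing conditions. This site selection has no precedent, and double coupling or hydrodebromination would give bromoarenes that are hard to separate.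
- The ring B bromination of A5: there are two equivalent, triply activated positions, so stopping at one bromine would rest on stoichiometry alone.
- The five-fold demethylation: five O-methyl groups would be carried through the route only to be removed at the end by a large excess of BBr3 on the finished tribromide.

**Retrosynthetic overview** (ring A = dibromocatechol ring; ring B = bromophloroglucinol ring, C-1' bearing the CH2, C-3' the Br, C-5' the H)
- Ring B alternates C–O carbons (C-2', C-4', C-6') with C-1', C-3', C-5', which is the pattern of a folded poly-β-carbonyl chain. It is cut at C-5'–C-6' back to the 4-hydroxy-2-pyrone 8, a lactone-masked 3,5-dioxopimelate that already holds the three ring B oxygens as carbonyl oxygens.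
- Pyrone 8 comes from 4-hydroxy-6-methyl-2-pyrone (a ready-made triketide), Boc2O and aldehyde 3. The CH2 bridge is the aldehyde carbon, joined to pyrone C-3 by Knoevenagel condensation/transfer hydrogenation, so no C–Br bond has to be chosen and no metal is used.
- Ring A is bought aromatic (5-bromovanillin); ring B is closed late, by lactone opening and Dieckmann condensation.
- The tert-butyl ester that makes C-5' nucleophilic then blocks it, so ring B has a single free position for bromination. The ester leaves as CO2 in the same BBr3 step that cleaves the only two O-methyl groups.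

Key step: step 5

Remark on the chemistry: 5-bromovanillin and 4-hydroxy-6-methyl-2H-pyran-2-one are taken as commercial; vidalol A is achiral, so no stereocentre has to be set.

Step 1
Reactants: 1 5-bromovanillin (3-bromo-4-hydroxy-5-methoxybenzaldehyde)
Product: 2 5,6-dibromovanillin (2,3-dibromo-4-hydroxy-5-methoxybenzaldehyde)
Conditions: Br2 (1.2 equiv), Fe powder (5 mol %), NaOAc (1.5 equiv), AcOH, rt
Reagents that add atoms: bromine, BrBr
Why: Electrophilic aromatic bromination, in which the position para to the methoxy group (C-6) is the most activated one left, while C-2 is flanked by the formyl and methoxy groups, so the second bromine should enter next to the first, as in the usual preparation of 5,6-dibromovanillin.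

Step 2
Reactants: 2 5,6-dibromovanillin
Product: 3 2,3-dibromo-4,5-dimethoxybenzaldehyde
Conditions: MeI (1.5 equiv), K2CO3 (2 equiv), DMF, rt
Reagents that add atoms: iodomethane, CI
Why: Williamson ether synthesis on an acidic bromophenol, which removes the para-hydroxybenzyl (quinone methide) fragmentation pathway that a free phenoxide would open in the basic key step.

Step 3
Reactants: 4 4-hydroxy-6-methyl-2H-pyran-2-one (triacetic acid lactone)
Product: 6 tert-butyl 2-(4-hydroxy-2-oxo-2H-pyran-6-yl)acetate, via dilithium pyrone dianion 5 (not isolated)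
Conditions: LDA (3.2 equiv), THF, −78 °C; Boc2O (1.05 equiv), −78 → −20 °C; cold 1 M HCl
Reagents that add atoms: di-tert-butyl dicarbonate, CC(C)(C)OC(=O)OC(=O)OC(C)(C)C
Why: Dianion chemistry of the pyrone followed by Claisen-type C-acylation: the second equivalent of base removes a proton from the 6-methyl group (vinylogous to the lactone carbonyl), this carbanion is far more nucleophilic than the 4-oxido group and should attack Boc2O at carbon, and the third equivalent of base takes up the more acidic product.

Step 4
Reactants: 3 2,3-dibromo-4,5-dimethoxybenzaldehyde; 6 tert-butyl 2-(4-hydroxy-2-oxo-2H-pyran-6-yl)acetate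
Product: 8 tert-butyl 2-{3-[(2,3-dibromo-4,5-dimethoxyphenyl)methyl]-4-hydroxy-2-oxo-2H-pyran-6-yl}acetate, via arylidene pyrandione 7 (not isolated)
Conditions: Hantzsch ester (diethyl 2,6-dimethyl-1,4-dihydropyridine-3,5-dicarboxylate, 1.1 equiv), L-proline (20 mol %), CH2Cl2/EtOH, rt
Reagents that add atoms: none
Why: Organocatalytic three-component reductive alkylation (Knoevenagel condensation, then transfer hydrogenation): pyrone C-3, the only carbon between two carbonyl-type carbons, condenses with the aldehyde through its proline iminium ion, and the Hantzsch ester should reduce arylidene 7 as it forms, which suppresses addition of a second pyrone and leaves both C–Br bonds untouched because neither a metal nor H2 is present.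

Step 5
Reactants: 8 tert-butyl 2-{3-[(2,3-dibromo-4,5-dimethoxyphenyl)methyl]-4-hydroxy-2-oxo-2H-pyran-6-yl}acetate
Product: 10 tert-butyl 3-[(2,3-dibromo-4,5-dimethoxyphenyl)methyl]-2,4,6-trihydroxybenzoate, via open-chain triketide diester 9 (not isolated)
Conditions: Mg(OMe)2 (4 equiv, solution in MeOH), MeOH, reflux, argon; then cold 1 M HCl
Reagents that add atoms: magnesium methoxide, C[O-].C[O-].[Mg+2] (its methoxy group is carried in 9 and leaves again as methanol; no atom of it stays in 10)
Why: Methoxide should open the lactone of 8 at C-2 to the magnesium-chelated 3,5-dioxopimelate 9, whose C-6, activated by both the C-5 ketone and the tert-butyl ester, attacks the new methyl ester carbon C-1 in a Dieckmann (intramolecular Claisen) condensation; loss of methoxide and enolization give the benzene-1,3,5-triol, so the net change is an isomerization of pyrone to arene. The closest known reaction type is the Mg(OMe)2-mediated conversion of pyrone-masked poly-β-carbonyl compounds into acylphloroglucinols by the Claisen mode, and the same Dieckmann closure is the ring-forming event of the classical malonate route to phloroglucinol carboxylates. Ring B closes by 6-exo-trig attack of the enolate carbon on the ester carbonyl and forms the C-5'–C-6' bond. No stereocentre is created, and the one in 9 (C-2, racemic) becomes an sp2 ring carbon. The selectivity needed is C-6 → C-1 over C-2 → C-7 and over relactonization: the second mode would send a tertiary carbanion against a tert-butyl ester and give a ring with a quaternary carbon that cannot aromatize, and lactone formation is reversible under methoxide, so the aromatic benzoate, held as its magnesium phenoxide, should be the only sink.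

Step 6
Reactants: 10 tert-butyl 3-[(2,3-dibromo-4,5-dimethoxyphenyl)methyl]-2,4,6-trihydroxybenzoate
Product: 11 tert-butyl 3-bromo-5-[(2,3-dibromo-4,5-dimethoxyphenyl)methyl]-2,4,6-trihydroxybenzoate
Conditions: NBS (1.0 equiv), MeCN, −20 → 0 °C, dark
Reagents that add atoms: N-bromosuccinimide, O=C1CCC(=O)N1Br
Why: Electrophilic aromatic bromination, in which the only unsubstituted carbon of ring B is activated by three hydroxy groups, the ester blocks the position that must keep its hydrogen, and ring A is deactivated by two bromines, so one equivalent of NBS should give a single monobromide.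

Step 7
Reactants: 11 tert-butyl 3-bromo-5-[(2,3-dibromo-4,5-dimethoxyphenyl)methyl]-2,4,6-trihydroxybenzoate
Product: 13 vidalol A, via trihydroxybenzoic acid 12 (not isolated)
Conditions: BBr3 (8 equiv), CH2Cl2, −78 °C → rt; evaporate volatiles; then H2O/MeCN, 45 °C, argon
Reagents that add atoms: none
Why: Lewis-acid cleavage of the two aryl methyl ethers (bromide takes each methyl group by SN2) and of the tert-butyl ester (the tert-butyl group leaves as a cation) by BBr3, after which the 2,4,6-trihydroxybenzoic acid 12 set free on hydrolysis should lose CO2 on gentle warming by protodecarboxylation through its keto tautomer, leaving hydrogen at C-5'.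

**Compound list**
1 | 5-bromovanillin (3-bromo-4-hydroxy-5-methoxybenzaldehyde) | COc1cc(C=O)cc(Br)c1O | starting material
2 | 5,6-dibromovanillin (2,3-dibromo-4-hydroxy-5-methoxybenzaldehyde) | COc1cc(C=O)c(Br)c(Br)c1O | intermediate
3 | 2,3-dibromo-4,5-dimethoxybenzaldehyde | COc1cc(C=O)c(Br)c(Br)c1OC | intermediate
4 | 4-hydroxy-6-methyl-2H-pyran-2-one (triacetic acid lactone) | Cc1cc(O)cc(=O)o1 | starting material
5 | dilithium dianion of 4 (4-oxido group and 6-CH2 carbanion; not isolated) | [Li+].[Li+].[CH2-]c1cc([O-])cc(=O)o1 | intermediate
6 | tert-butyl 2-(4-hydroxy-2-oxo-2H-pyran-6-yl)acetate | CC(C)(C)OC(=O)Cc1cc(O)cc(=O)o1 | intermediate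
7 | tert-butyl 2-{3-[(2,3-dibromo-4,5-dimethoxyphenyl)methylidene]-2,4-dioxo-3,4-dihydro-2H-pyran-6-yl}acetate (alkene geometry not controlled; not isolated) | CC(C)(C)OC(=O)CC1=CC(=O)C(=Cc2cc(OC)c(OC)c(Br)c2Br)C(=O)O1 | intermediate
8 | tert-butyl 2-{3-[(2,3-dibromo-4,5-dimethoxyphenyl)methyl]-4-hydroxy-2-oxo-2H-pyran-6-yl}acetate | CC(C)(C)OC(=O)Cc1cc(O)c(Cc2cc(OC)c(OC)c(Br)c2Br)c(=O)o1 | intermediate
9 | 7-tert-butyl 1-methyl 2-[(2,3-dibromo-4,5-dimethoxyphenyl)methyl]-3,5-dioxoheptanedioate (racemic; present as magnesium chelate; not isolated) | COC(=O)C(Cc1cc(OC)c(OC)c(Br)c1Br)C(=O)CC(=O)CC(=O)OC(C)(C)C | intermediate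
10 | tert-butyl 3-[(2,3-dibromo-4,5-dimethoxyphenyl)methyl]-2,4,6-trihydroxybenzoate | CC(C)(C)OC(=O)c1c(O)cc(O)c(Cc2cc(OC)c(OC)c(Br)c2Br)c1O | intermediate
11 | tert-butyl 3-bromo-5-[(2,3-dibromo-4,5-dimethoxyphenyl)methyl]-2,4,6-trihydroxybenzoate | CC(C)(C)OC(=O)c1c(O)c(Br)c(O)c(Cc2cc(OC)c(OC)c(Br)c2Br)c1O | intermediate
12 | 3-bromo-5-[(2,3-dibromo-4,5-dihydroxyphenyl)methyl]-2,4,6-trihydroxybenzoic acid (not isolated) | OC(=O)c1c(O)c(Br)c(O)c(Cc2cc(O)c(O)c(Br)c2Br)c1O | intermediate
13 | vidalol A, 2-bromo-4-[(2,3-dibromo-4,5-dihydroxyphenyl)methyl]benzene-1,3,5-triol (achiral) | Oc1cc(Cc2c(O)cc(O)c(Br)c2O)c(Br)c(Br)c1O | target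

Total step count: 7. Longest linear sequence: 6 (steps 1, 2, 4, 5, 6, 7); the pyrone branch (step 3) joins at step 4.

**Steps most likely to fail**

Step 5 (ring opening/Dieckmann). The pyronate anion may resist attack by methoxide, so that transesterification of the tert-butyl ester or retro-Claisen cleavage of the chain overtakes ring closure. The fallback sets out from 3 and comes back at 10; it makes the CH2–ring B bond by classical polarity on a preformed ring. Aldehyde 3 would be reduced with NaBH4 to (2,3-dibromo-4,5-dimethoxyphenyl)methanol F1 and converted with PBr3 into 2,3-dibromo-1-(bromomethyl)-4,5-dimethoxybenzene F2. The phenoxide of tert-butyl 2,4,6-trihydroxybenzoate F3 (from commercial 2,4,6-trihydroxybenzoic acid and tert-butyl 2,2,2-trichloroacetimidate) would then be C-benzylated with F2 (NaOMe, MeOH, 0 °C, F3 in excess) to give 10.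

Step 3 (acylation of the pyrone dianion). Acyl transfer to the 4-oxido oxygen or to the amide base in place of C-7, and proton exchange between product and dianion, may leave mostly unchanged pyrone. The fallback sets out from 4 and comes back at 6. Dianion 5 would be carboxylated with CO2, a carbon electrophile that binds the oxido group only reversibly, to give 2-(4-hydroxy-2-oxo-2H-pyran-6-yl)acetic acid F4. F4 would then be esterified with tert-butanol under Steglich conditions (DCC, DMAP cat., tBuOH/CH2Cl2, 0 °C → rt) to give 6.

Step 7 (demethylation, ester cleavage and decarboxylation in one operation). Protodebromination of ring B, acid-induced cleavage of the diarylmethane bond, or incomplete loss of CO2 may occur while the free polyphenol is warmed in aqueous HBr. The fallback sets out from 11 and comes back at 13; it separates the two events. The tert-butyl ester would be cleaved with TMSOTf/2,6-lutidine (CH2Cl2, 0 °C) and the silyl groups removed with methanol to give 3-bromo-5-[(2,3-dibromo-4,5-dimethoxyphenyl)methyl]-2,4,6-trihydroxybenzoic acid F5. F5 would lose CO2 in acetate buffer (pH 5, 40 °C) to give 2-bromo-4-[(2,3-dibromo-4,5-dimethoxyphenyl)methyl]benzene-1,3,5-triol F6. F6 would then be demethylated with BBr3 at −78 → 0 °C and quenched cold with methanol, so that the free bromophloroglucinol never meets warm acid.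

**Further compounds**
F1 | step 5 | (2,3-dibromo-4,5-dimethoxyphenyl)methanol | COc1cc(CO)c(Br)c(Br)c1OC
F2 | step 5 | 2,3-dibromo-1-(bromomethyl)-4,5-dimethoxybenzene | COc1cc(CBr)c(Br)c(Br)c1OC
F3 | step 5 | tert-butyl 2,4,6-trihydroxybenzoate | CC(C)(C)OC(=O)c1c(O)cc(O)cc1O
F4 | step 3 | 2-(4-hydroxy-2-oxo-2H-pyran-6-yl)acetic acid | OC(=O)Cc1cc(O)cc(=O)o1
F5 | step 7 | 3-bromo-5-[(2,3-dibromo-4,5-dimethoxyphenyl)methyl]-2,4,6-trihydroxybenzoic acid | COc1cc(Cc2c(O)c(Br)c(O)c(C(O)=O)c2O)c(Br)c(Br)c1OC
F6 | step 7 | 2-bromo-4-[(2,3-dibromo-4,5-dimethoxyphenyl)methyl]benzene-1,3,5-triol | COc1cc(Cc2c(O)cc(O)c(Br)c2O)c(Br)c(Br)c1OC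
A1 | direct plan | guaiacol (2-methoxyphenol) | COc1ccccc1O
A2 | direct plan | 2,3,4-tribromo-6-methoxyphenol | COc1cc(Br)c(Br)c(Br)c1O
A3 | direct plan | 1,2,3-tribromo-4,5-dimethoxybenzene | COc1cc(Br)c(Br)c(Br)c1OC
A4 | direct plan | 2,4,6-trimethoxybenzaldehyde | COc1cc(OC)c(C=O)c(OC)c1
A5 | direct plan | 2-[(2,3-dibromo-4,5-dimethoxyphenyl)methyl]-1,3,5-trimethoxybenzene | COc1cc(OC)c(Cc2cc(OC)c(OC)c(Br)c2Br)c(OC)c1
A6 | direct plan | 2-bromo-4-[(2,3-dibromo-4,5-dimethoxyphenyl)methyl]-1,3,5-trimethoxybenzene | COc1cc(OC)c(Cc2cc(OC)c(OC)c(Br)c2Br)c(OC)c1Br
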